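**Retrosynthetic overview**
1. Target ⇒ C5 carbinol (as its PMB ether) by late oxidation; the side-chain oxirane from a prenyl alkene by reagent-controlled Shi epoxidation; both angelates by mixed-anhydride acylation.
2. Key bond C8–C9: asymmetric allylboration of the ring-bound 2-substituted acrolein (C8 aldehyde) with a B-allyl diisopinocampheylborane; the allyl terminus becomes prenyl by cross-metathesis.
3. The acrolein comes from ene chlorination and N-oxide oxidation of the isopropenyl group of a fully oxygenated ring.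
4. All ring oxygens are placed on (R)-carvone: Rubottom oxidation (C6), then reduction, directed epoxidation, selenide opening and oxidative 1,3-transposition (C2), reduction, and a second directed epoxidation (C3–C4).
5. Ring order: the carbocycle is bought with carvone; a temporary oxirane (step 5) is destroyed in step 7; the ring oxirane is made in step 10 and the side-chain oxirane last (step 19).

Convention: locants are those of the target throughout (ring C1 carries the side chain, C2 OAng, C3–C4 oxirane with C4–Me, C5 C=O, C6 OAc; side chain C7(=CH2)–C8–C9–C10–C11); cis/trans are relative to the C1 substituent; in these locants the target is 1R,2S,3S,4S,6S,8R,10S.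

**Step 1**
Reactants: 1 (R)-(−)-carvone
Product: 3 trimethylsilyl dienol ether of carvone (5-OTMS-3,5-diene), via lithium dienolate 2 (not isolated)
Conditions: LiN(iPr)2, THF, −78 °C; then Me3SiCl, −78 → 0 °C
Reagents that add atoms: chlorotrimethylsilane C[Si](C)(C)Cl
Why: Kinetic deprotonation of the enone at the C6 methylene by the hindered amide and O-silylation of the enolate give the cross-conjugated silyl dienol ether without touching C1.

**Step 2**
Reactants: 3 trimethylsilyl dienol ether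
Product: 5 trans-6-hydroxycarvone, via 6-trimethylsilyloxy ketone 4 (not isolated)
Conditions: mCPBA (1.0 equiv), NaHCO3, CH2Cl2, −20 °C; then 1 M HCl, THF, 0 °C
Reagents that add atoms: mCPBA O=C(OO)c1cccc(Cl)c1
Why: Rubottom oxidation: the electron-rich silyl enol ether is epoxidised much faster than the isopropenyl group and anti to it, and the silyloxy-oxirane collapses to the silyloxy ketone that acid hydrolyses, which sets C6–O trans to the C1 substituent.

**Step 3**
Reactants: 5 trans-6-hydroxycarvone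
Product: 6 trans-6-(triisopropylsilyloxy)carvone
Conditions: TIPSOTf, 2,6-lutidine, CH2Cl2, −78 → 0 °C
Reagents that add atoms: triisopropylsilyl triflate CC(C)[Si](OS(=O)(=O)C(F)(F)F)(C(C)C)C(C)C
Why: Standard silylation of a secondary alcohol with a silyl triflate and a hindered pyridine base; TIPS is chosen because it does not migrate in step 6.

**Step 4**
Reactants: 6 silyloxy enone
Product: 7 allylic alcohol (3-ene; 5-OH cis; 6-OTIPS trans)
Conditions: NaBH4, CeCl3·7H2O, MeOH, −78 °C
Reagents that add atoms: none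
Why: Luche 1,2-reduction with axial hydride delivery gives the pseudo-equatorial 5-OH, trans to 6-OTIPS and cis to the isopropenyl group (a temporary centre that is reoxidised in step 21).

**Step 5**
Reactants: 7 allylic alcohol
Product: 8 epoxy alcohol (3,4-oxirane cis to 5-OH)
Conditions: VO(acac)2 (5 mol%), t-BuOOH, CH2Cl2, 0 °C → rt
Reagents that add atoms: tert-butyl hydroperoxide CC(C)(C)OO
Why: Hydroxyl-directed vanadium-catalysed epoxidation delivers oxygen syn to the allylic 5-OH and leaves the remote isopropenyl alkene untouched.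

**Step 6**
Reactants: 8 epoxy alcohol
Product: 9 5-O-PMB ether of 8
Conditions: NaH, 4-methoxybenzyl bromide, Bu4NI (cat.), THF/DMF, 0 °C → rt
Reagents that add atoms: 4-methoxybenzyl bromide COc1ccc(CBr)cc1
Why: Williamson etherification; the cis oxirane cannot undergo Payne rearrangement and the TIPS group does not migrate, so no centre changes.

**Step 7**
Reactants: 9 PMB ether
Product: 12 tertiary allylic alcohol (2-ene; 4-OH cis; 5-OPMB; 6-OTIPS), via 3-phenylselanyl-4-ol 10 (not isolated), via selenoxide 11 (not isolated)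
Conditions: (PhSe)2, NaBH4, EtOH, reflux; then THF, 30% H2O2, 0 °C → rt
Reagents that add atoms: none
Why: Sharpless–Lauer sequence: the selenolate opens the oxirane at the less hindered C3 by trans-diaxial SN2 attack, and the selenoxide syn-elimination can only take a C2 hydrogen, giving the 2,3-alkene and the tertiary 4-ol.

**Step 8**
Reactants: 12 tertiary allylic alcohol
Product: 13 enone (1-isopropenyl-4-methyl-5-OPMB-6-OTIPS-cyclohex-3-en-2-one)
Conditions: pyridinium chlorochromate [C5H5NH][CrO3Cl], NaOAc, 4 Å molecular sieves, CH2Cl2, rt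
Reagents that add atoms: pyridinium chlorochromate [O-][Cr](=O)(=O)Cl.c1cc[nH+]cc1
Why: Babler–Dauben oxidative 1,3-transposition: the tertiary chromate ester undergoes a [3,3] shift to C2 and is oxidised there, which moves the oxygen to C2.

**Step 9**
Reactants: 13 enone
Product: 14 allylic alcohol (2-OH cis to the C1 isopropenyl)
Conditions: LiBH(s-Bu)3, THF, −78 °C; NaOH, H2O2 work-up, 0 °C
Reagents that add atoms: none
Why: The β,β-disubstituted enone undergoes 1,2-reduction, and the bulky trialkylborohydride is expected to attack from the face opposite the adjacent C1 substituent, giving the pseudo-axial 2-OH cis to it.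

**Step 10**
Reactants: 14 allylic alcohol
Product: 15 epoxy alcohol (3,4-oxirane cis to 2-OH and to the C1 substituent)
Conditions: VO(acac)2 (5 mol%), t-BuOOH (1.2 equiv), CH2Cl2, 0 °C
Reagents that add atoms: tert-butyl hydroperoxide CC(C)(C)OO
Why: Hydroxyl-directed epoxidation from the pseudo-axial allylic 2-OH sets C3 and C4 syn to it; the allylic ring alkene reacts far faster than the homoallylic isopropenyl alkene.

**Step 11**
Reactants: 15 epoxy alcohol; 16 angelic acid
Product: 17 2-O-angelate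
Conditions: 16, 2,4,6-trichlorobenzoyl chloride, Et3N, toluene, rt; then 15, 80 °C
Reagents that add atoms: angelic acid C/C=C(/C)C(=O)O
Why: Yamaguchi-type mixed-anhydride esterification without DMAP, conditions chosen to avoid angelate-to-tiglate isomerisation; C2 keeps its configuration.

**Step 12**
Reactants: 17 2-O-angelate
Product: 18 6-alcohol
Conditions: HF·pyridine, pyridine, THF, 0 °C → rt
Reagents that add atoms: none
Why: Buffered fluoride desilylation; the oxirane, flanked by two oxygenated carbons, the ester and the PMB ether survive.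

**Step 13**
Reactants: 18 6-alcohol
Product: 19 6-acetate
Conditions: Ac2O, pyridine, DMAP (cat.), CH2Cl2, rt
Reagents that add atoms: acetic anhydride CC(=O)OC(C)=O
Why: Simple acetylation of the only free hydroxyl, with retention at C6.

**Step 14**
Reactants: 19 6-acetate
Product: 20 allylic chloride (C1 substituent = 3-chloroprop-1-en-2-yl)
Conditions: Ca(OCl)2, CO2 (dry ice), CH2Cl2/H2O, 0 °C
Reagents that add atoms: calcium hypochlorite [Ca+2].[O-]Cl.[O-]Cl
Why: Ene-type allylic chlorination by HOCl: electrophilic chlorine adds to the terminal CH2 of the only electron-rich alkene and a methyl proton is lost, while the conjugated angelate alkene is inert.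

**Step 15**
Reactants: 20 allylic chloride
Product: 22 enal (C8 aldehyde on the C7 methylene unit), via allyloxytrimethylammonium chloride 21 (not isolated)
Conditions: Me3NO (anhydrous, 3 equiv), DMSO, rt
Reagents that add atoms: trimethylamine N-oxide C[N+](C)(C)[O-]
Why: Ganem (Kornblum-type) oxidation: SN2 O-alkylation of the N-oxide by the allylic chloride followed by elimination of the amine gives the 2-substituted acrolein under non-hydrolytic conditions.

**Step 16** (key C–C bond formation)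
Reactants: 22 enal; 23 B-allylbis(isopinocampheyl)borane from (−)-α-pinene (made from (+)-Ipc2BOMe)
Product: 25 (8R)-homoallylic alcohol, via diisopinocampheylborinate 24 (not isolated)
Conditions: 23 (1 M in pentane, 1.5 equiv), Et2O, −78 °C; then NaBO3·4H2O, THF/H2O, rt
Reagents that add atoms: B-allylbis(isopinocampheyl)borane C=CCB([C@H]1C[C@H]2C[C@@H]([C@@H]1C)C2(C)C)[C@H]1C[C@H]2C[C@@H]([C@@H]1C)C2(C)C
Why: Brown asymmetric allylboration (carbonyl allylation) through a closed six-membered chair transition state; the isopinocampheyl groups control the aldehyde face and give the 8R carbinol, and esters and the oxirane do not react at −78 °C.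

**Step 17**
Reactants: 25 homoallylic alcohol; 26 2-methylbut-2-ene
Product: 27 (8R)-prenyl carbinol
Conditions: second-generation Grubbs catalyst RuCl2(H2IMes)(PCy3)(=CHPh) (5 mol%), 1,4-benzoquinone (10 mol%), 26/CH2Cl2 (1:1), 40 °C, sealed tube
Reagents that add atoms: 2-methylbut-2-ene CC=C(C)C
Why: Olefin cross-metathesis of the monosubstituted alkene with excess 2-methylbut-2-ene installs the isopropylidene end; the hindered 1,1-disubstituted and conjugated alkenes do not react, and it is run before acylation to exclude ring-closing metathesis onto an angelate.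

**Step 18**
Reactants: 27 prenyl carbinol; 16 angelic acid
Product: 28 2,8-bis-angelate
Conditions: 16, 2,4,6-trichlorobenzoyl chloride, Et3N, toluene, rt; then 27, 80 °C
Reagents that add atoms: angelic acid C/C=C(/C)C(=O)O
Why: Same mixed-anhydride esterification as step 11, with retention at C8.

**Step 19**
Reactants: 28 bis-angelate
Product: 29 (10S)-10,11-epoxide
Conditions: L-fructose-derived Shi ketone (30 mol%), Oxone (2KHSO5·KHSO4·K2SO4), K2CO3, Bu4NHSO4, aq Na2B4O7 buffer, MeCN/CH2(OMe)2, 0 °C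
Reagents that add atoms: potassium peroxymonosulfate [K+].[O-]S(=O)(=O)OO
Why: Shi asymmetric epoxidation: the chiral dioxirane attacks only the electron-rich trisubstituted alkene through a spiro transition state, and the L-fructose-derived ketone gives the 10S oxirane by reagent control.

**Step 20**
Reactants: 29 epoxide
Product: 30 C5 alcohol
Conditions: DDQ, CH2Cl2/pH 7 phosphate buffer (10:1), 0 °C → rt
Reagents that add atoms: none
Why: Oxidative PMB cleavage (benzylic hydride abstraction, then hydrolysis) under neutral conditions, so both oxiranes and the esters survive and the neighbouring acetate does not migrate.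

**Step 21**
Reactants: 30 C5 alcohol
Product: 31 CNP0407453.2 (target)
Conditions: Dess–Martin periodinane, NaHCO3, CH2Cl2, 0 °C → rt
Reagents that add atoms: none
Why: Dess–Martin oxidation of the hindered secondary alcohol to the epoxy ketone under buffered conditions that do not epimerise C6.

**Compound list**
1 | (R)-(−)-carvone | C=C(C)[C@@H]1CC=C(C)C(=O)C1 | starting material
2 | lithium dienolate of carvone (C5–O, C5=C6; not isolated) | [Li+].C=C(C)[C@@H]1CC=C(C)C([O-])=C1 | intermediate
3 | trimethylsilyl dienol ether of carvone (5-OTMS-3,5-diene) | C=C(C)[C@@H]1CC=C(C)C(O[Si](C)(C)C)=C1 | intermediate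
4 | trans-6-(trimethylsilyloxy)carvone (not isolated) | C=C(C)[C@@H]1CC=C(C)C(=O)[C@H]1O[Si](C)(C)C | intermediate
5 | trans-6-hydroxycarvone, (5S,6S) in carvone numbering | C=C(C)[C@@H]1CC=C(C)C(=O)[C@H]1O | intermediate
6 | trans-6-(triisopropylsilyloxy)carvone | C=C(C)[C@@H]1CC=C(C)C(=O)[C@H]1O[Si](C(C)C)(C(C)C)C(C)C | intermediate
7 | 1-isopropenyl-4-methyl-6-OTIPS-cyclohex-3-en-5-ol, 5-OH cis, 6-OTIPS trans | C=C(C)[C@@H]1CC=C(C)[C@H](O)[C@H]1O[Si](C(C)C)(C(C)C)C(C)C | intermediate
8 | 3,4-epoxy-5-ol, oxirane O and 5-OH cis, 6-OTIPS trans | C=C(C)[C@@H]1C[C@@H]2O[C@]2(C)[C@H](O)[C@H]1O[Si](C(C)C)(C(C)C)C(C)C | intermediate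
9 | 5-O-(4-methoxybenzyl) ether of 8 | C=C(C)[C@@H]1C[C@@H]2O[C@]2(C)[C@H](OCc2ccc(OC)cc2)[C@H]1O[Si](C(C)C)(C(C)C)C(C)C | intermediate
10 | 3-phenylselanyl-4-ol, SePh trans, 4-OH cis (not isolated) | C=C(C)[C@@H]1C[C@@H]([Se]c2ccccc2)[C@](C)(O)[C@H](OCc2ccc(OC)cc2)[C@H]1O[Si](C(C)C)(C(C)C)C(C)C | intermediate
11 | selenoxide of 10 (not isolated) | C=C(C)[C@@H]1C[C@@H]([Se](=O)c2ccccc2)[C@](C)(O)[C@H](OCc2ccc(OC)cc2)[C@H]1O[Si](C(C)C)(C(C)C)C(C)C | intermediate
12 | tertiary allylic alcohol, 2-ene, 4-OH cis, 5-OPMB cis, 6-OTIPS trans | C=C(C)[C@@H]1C=C[C@](C)(O)[C@H](OCc2ccc(OC)cc2)[C@H]1O[Si](C(C)C)(C(C)C)C(C)C | intermediate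
13 | 1-isopropenyl-4-methyl-5-OPMB-6-OTIPS-cyclohex-3-en-2-one | C=C(C)[C@@H]1C(=O)C=C(C)[C@H](OCc2ccc(OC)cc2)[C@H]1O[Si](C(C)C)(C(C)C)C(C)C | intermediate
14 | cyclohex-3-en-2-ol, 2-OH cis | C=C(C)[C@@H]1[C@H](O)C=C(C)[C@H](OCc2ccc(OC)cc2)[C@H]1O[Si](C(C)C)(C(C)C)C(C)C | intermediate
15 | 3,4-epoxy-2-ol, oxirane cis to 2-OH | C=C(C)[C@@H]1[C@H](O)[C@@H]2O[C@]2(C)[C@H](OCc2ccc(OC)cc2)[C@H]1O[Si](C(C)C)(C(C)C)C(C)C | intermediate
16 | angelic acid, (Z)-2-methylbut-2-enoic acid | C/C=C(/C)C(=O)O | starting material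
17 | 2-O-angelate of 15 | C=C(C)[C@@H]1[C@H](OC(=O)/C(C)=C\C)[C@@H]2O[C@]2(C)[C@H](OCc2ccc(OC)cc2)[C@H]1O[Si](C(C)C)(C(C)C)C(C)C | intermediate
18 | 6-alcohol, 2-OAng, 5-OPMB | C=C(C)[C@@H]1[C@H](OC(=O)/C(C)=C\C)[C@@H]2O[C@]2(C)[C@H](OCc2ccc(OC)cc2)[C@H]1O | intermediate
19 | 6-acetate, 2-OAng, 5-OPMB | C=C(C)[C@@H]1[C@H](OC(=O)/C(C)=C\C)[C@@H]2O[C@]2(C)[C@H](OCc2ccc(OC)cc2)[C@H]1OC(C)=O | intermediate
20 | allylic chloride, C1 substituent 3-chloroprop-1-en-2-yl | C=C(CCl)[C@@H]1[C@H](OC(=O)/C(C)=C\C)[C@@H]2O[C@]2(C)[C@H](OCc2ccc(OC)cc2)[C@H]1OC(C)=O | intermediate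
21 | allyloxytrimethylammonium chloride from 20 (not isolated) | C=C(CO[N+](C)(C)C)[C@@H]1[C@H](OC(=O)/C(C)=C\C)[C@@H]2O[C@]2(C)[C@H](OCc2ccc(OC)cc2)[C@H]1OC(C)=O.[Cl-] | intermediate
22 | enal, C1 substituent 3-oxoprop-1-en-2-yl | C=C(C=O)[C@@H]1[C@H](OC(=O)/C(C)=C\C)[C@@H]2O[C@]2(C)[C@H](OCc2ccc(OC)cc2)[C@H]1OC(C)=O | intermediate
23 | B-allylbis(isopinocampheyl)borane from (−)-α-pinene | C=CCB([C@H]1C[C@H]2C[C@@H]([C@@H]1C)C2(C)C)[C@H]1C[C@H]2C[C@@H]([C@@H]1C)C2(C)C | starting material
24 | diisopinocampheylborinate of 25 (not isolated) | C=C([C@@H]1[C@H](OC(=O)/C(C)=C\C)[C@@H]2O[C@]2(C)[C@H](OCc2ccc(OC)cc2)[C@H]1OC(C)=O)[C@@H](CC=C)OB([C@H]1C[C@H]2C[C@@H]([C@@H]1C)C2(C)C)[C@H]1C[C@H]2C[C@@H]([C@@H]1C)C2(C)C | intermediate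
25 | (8R)-homoallylic alcohol | C=C([C@@H]1[C@H](OC(=O)/C(C)=C\C)[C@@H]2O[C@]2(C)[C@H](OCc2ccc(OC)cc2)[C@H]1OC(C)=O)[C@@H](CC=C)O | intermediate
26 | 2-methylbut-2-ene | CC=C(C)C | starting material
27 | (8R)-prenyl carbinol | C=C([C@@H]1[C@H](OC(=O)/C(C)=C\C)[C@@H]2O[C@]2(C)[C@H](OCc2ccc(OC)cc2)[C@H]1OC(C)=O)[C@@H](CC=C(C)C)O | intermediate
28 | 2,8-bis-angelate | C=C([C@@H]1[C@H](OC(=O)/C(C)=C\C)[C@@H]2O[C@]2(C)[C@H](OCc2ccc(OC)cc2)[C@H]1OC(C)=O)[C@@H](CC=C(C)C)OC(=O)/C(C)=C\C | intermediate
29 | (10S)-10,11-epoxide, 5-OPMB | C=C([C@@H]1[C@H](OC(=O)/C(C)=C\C)[C@@H]2O[C@]2(C)[C@H](OCc2ccc(OC)cc2)[C@H]1OC(C)=O)[C@@H](C[C@@H]1OC1(C)C)OC(=O)/C(C)=C\C | intermediate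
30 | C5 alcohol, 5-OH cis | C=C([C@@H]1[C@H](OC(=O)/C(C)=C\C)[C@@H]2O[C@]2(C)[C@H](O)[C@H]1OC(C)=O)[C@@H](C[C@@H]1OC1(C)C)OC(=O)/C(C)=C\C | intermediate
31 | CNP0407453.2 | C=C([C@@H]1[C@H](OC(=O)/C(C)=C\C)[C@@H]2O[C@]2(C)C(=O)[C@H]1OC(C)=O)[C@@H](C[C@@H]1OC1(C)C)OC(=O)/C(C)=C\C | target

**Totals**
Total step count: 21. Longest linear sequence: 21 steps (1 → 31); 16, 23 and 26 are purchased.

**Three steps most likely to fail**

Step 9 (which face of the C2 carbonyl the hydride takes is not secure for a cyclohexenone). Fallback: set out from 13. Luche reduction (NaBH4, CeCl3·7H2O, MeOH, −78 °C, axial delivery) is expected to give the C2-epimeric allylic alcohol F1, which is also the unwanted epimer that step 9 would leave. Mitsunobu reaction (4-nitrobenzoic acid, PPh3, DIAD, toluene, 0 °C → rt) inverts C2 to the cis 4-nitrobenzoate F2, and K2CO3 in MeOH returns to 14. The centre is then set by SN2 inversion and not by the hydride face.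

Step 11 (acylation of a hindered pseudo-axial hydroxyl with an acid that isomerises easily). Fallback: set out from 15. DCC/DMAP esterification with 2-[bis(2,2,2-trifluoroethoxy)phosphoryl]propanoic acid gives the phosphonopropionate F3. Still–Gennari olefination (KN(SiMe3)2, 18-crown-6, THF, −78 °C, acetaldehyde) then builds the Z-alkene on the ester and comes back at 17.

Step 14 (ene chlorination of a hindered isopropenyl group beside a PMB ether and an angelate). Fallback: set out from 19. Direct allylic oxidation (SeO2 cat., t-BuOOH, CH2Cl2, rt) gives the primary allylic alcohol F4, and MnO2 in CH2Cl2 oxidises it to enal 22, bypassing 20 and step 15.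

**Further compounds**
F1 | step 9 | C2-epimer of 14 (2-OH trans to the C1 isopropenyl) | C=C(C)[C@@H]1[C@@H](O)C=C(C)[C@H](OCc2ccc(OC)cc2)[C@H]1O[Si](C(C)C)(C(C)C)C(C)C
F2 | step 9 | 4-nitrobenzoate of 14 (2-O cis) | C=C(C)[C@@H]1[C@H](OC(=O)c2ccc([N+](=O)[O-])cc2)C=C(C)[C@H](OCc2ccc(OC)cc2)[C@H]1O[Si](C(C)C)(C(C)C)C(C)C
F3 | step 11 | 2-O-[2-(bis(2,2,2-trifluoroethoxy)phosphoryl)propanoate] of 15 | C=C(C)[C@@H]1[C@H](OC(=O)C(C)P(=O)(OCC(F)(F)F)OCC(F)(F)F)[C@@H]2O[C@]2(C)[C@H](OCc2ccc(OC)cc2)[C@H]1O[Si](C(C)C)(C(C)C)C(C)C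
F4 | step 14 | primary allylic alcohol, C1 substituent 3-hydroxyprop-1-en-2-yl | C=C(CO)[C@@H]1[C@H](OC(=O)/C(C)=C\C)[C@@H]2O[C@]2(C)[C@H](OCc2ccc(OC)cc2)[C@H]1OC(C)=O
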